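**Plan**
Germacrane numbering: lactone C12(=O)–O–C6 with C7 and C11=C13; C8 carries the angelate; ether C5–O–C10; ketone C1, alkene C2=C3; C4 carries C15H2OH.
Retrosynthesis cuts, in order: the C15 O–Si bond; C2=C3 (ring-closing metathesis) and C1–C2 (acylation of a vinyl group); the angelate C–O bond; C5–C6 and C7–C8 together; C9–C10 (enolate alkylation); the two acetal C–O bonds at C5; C4–C15.
Enabling feature: C6 and C7, the two sp3 carbons of the α-methylene-γ-butyrolactone, each bear an oxygenated CH (C5, C8), and these are tied 1,5 through the ether oxygen (C5–O–C10–C9–C8). An acetal carbon and an aldehyde hanging on one oxygen can therefore take up a butenolide C5/C4 dinucleophile and close the oxepane ring A (O, C5–C10) with the lactone in one operation.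
Forward: furan dinucleophile 5; C4 fragment 14; dioxolanone 17 from (R)-lactic acid, prenylation, ozonolysis to 21; annulation gives ring A plus lactone (24); angelate; vinyl ketone; metathesis closes the oxepenone ring B (28); desilylation.
Stereochemistry: C4 from the oxazolidinone auxiliary; C10 from (R)-lactic acid, relayed through the acetal carbon C5 (self-regeneration of the stereocentre); C5 by invertive opening of that acetal; C6, C7, C8 in the annulation; the angelate geometry from angelic acid.

Key step: step 13

Assumption: the SMILES is taken literally; it puts the ether oxygen on opposite faces of the ten-membered ring at C5 and C10 (a trans-bridged, inside–outside 11-oxabicyclo[4.4.1]undecene, as in the ingenane skeleton), and the route is built for exactly that configuration.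

Step 1
Reactants: 1 furan-2(5H)-one
Product: 3 3-bromofuran-2(5H)-one, via dibromolactone 2 (not isolated)
Conditions: Br2, CH2Cl2, 0 °C → rt; then Et3N, 0 °C
Reagents that add atoms: bromine, BrBr
Why: Anti addition of bromine to the enoate followed by amine-induced E1cB loss of HBr (acidic C3–H, C4 bromide) should give the α-bromobutenolide (bromination–dehydrobromination).

Step 2
Reactants: 3 3-bromofuran-2(5H)-one
Product: 4 3-[(trimethylsilyl)methyl]furan-2(5H)-one
Conditions: Me3SiCH2MgCl, ZnCl2, THF, 0 °C; then 3, Pd(PPh3)4 (5 mol %), THF, rt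
Reagents that add atoms: (trimethylsilyl)methylmagnesium chloride, C[Si](C)(C)C[Mg]Cl
Why: Negishi cross-coupling of the activated α-bromo enoate with the silylmethylzinc reagent, which the lactone tolerates, should install the allylsilane.

Step 3
Reactants: 4 3-[(trimethylsilyl)methyl]furan-2(5H)-one
Product: 5 trimethyl({3-[(trimethylsilyl)methyl]furan-2-yl}oxy)silane
Conditions: TMSOTf, Et3N, CH2Cl2, 0 °C
Reagents that add atoms: trimethylsilyl trifluoromethanesulfonate, C[Si](C)(C)OS(=O)(=O)C(F)(F)F
Why: Soft enolisation at the γ-CH2 gives the aromatic 2-silyloxyfuran (silyl dienol ether formation) and leaves the C–Si bond alone.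

Step 4
Reactants: 6 (S)-4-benzyloxazolidin-2-one, 7 but-3-enoic acid
Product: 9 (S)-4-benzyl-3-(but-3-enoyl)oxazolidin-2-one, via mixed pivalic anhydride 8 (not isolated)
Conditions: 7, PivCl, Et3N, THF, −20 °C; then 6, LiCl, −20 °C → rt
Reagents that add atoms: none
Why: N-acylation of the auxiliary through the mixed anhydride, attacked at its less hindered carbonyl, should give the imide (Evans auxiliary attachment).

Step 5
Reactants: 9 (S)-4-benzyl-3-(but-3-enoyl)oxazolidin-2-one
Product: 11 (S)-4-benzyl-3-[(R)-2-(hydroxymethyl)but-3-enoyl]oxazolidin-2-one, via titanium enolate 10 (not isolated)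
Conditions: TiCl4, i-Pr2NEt, CH2Cl2, 0 °C; then 1,3,5-trioxane, TiCl4, 0 °C
Reagents that add atoms: 1,3,5-trioxane, C1OCOCO1
Why: Evans titanium-enolate hydroxymethylation: the chelated Z-enolate reacts at its α-carbon with the formaldehyde equivalent on the face away from the benzyl group, which sets C4.

Step 6
Reactants: 11 (S)-4-benzyl-3-[(R)-2-(hydroxymethyl)but-3-enoyl]oxazolidin-2-one
Product: 12 (S)-4-benzyl-3-[(R)-2-{[tert-butyl(diphenyl)silyl]oxymethyl}but-3-enoyl]oxazolidin-2-one
Conditions: TBDPSCl, imidazole, CH2Cl2, 0 °C → rt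
Reagents that add atoms: tert-butyl(chloro)diphenylsilane, CC(C)(C)[Si](Cl)(c1ccccc1)c1ccccc1
Why: Silylation of the primary alcohol fixes the difference between the two CH2O arms before the auxiliary is removed.

Step 7
Reactants: 12 (S)-4-benzyl-3-[(R)-2-{[tert-butyl(diphenyl)silyl]oxymethyl}but-3-enoyl]oxazolidin-2-one
Product: 13 (S)-2-{[tert-butyl(diphenyl)silyl]oxymethyl}but-3-en-1-ol
Conditions: LiBH4, MeOH (1 equiv), Et2O, 0 °C
Reagents that add atoms: none
Why: Reductive cleavage of the imide with LiBH4 should give the primary alcohol without touching the stereocentre and return the auxiliary.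

Step 8
Reactants: 13 (S)-2-{[tert-butyl(diphenyl)silyl]oxymethyl}but-3-en-1-ol
Product: 14 (R)-2-{[tert-butyl(diphenyl)silyl]oxymethyl}but-3-enal
Conditions: Dess–Martin periodinane, CH2Cl2, 0 °C → rt; used at once
Reagents that add atoms: none
Why: Dess–Martin oxidation under neutral conditions gives the α-vinyl aldehyde, which is used directly so that its α-centre is not lost by enolisation.

Step 9
Reactants: 15 (R)-lactic acid
Product: 16 trimethylsilyl (R)-2-[(trimethylsilyl)oxy]propanoate
Conditions: TMSCl, Et3N, CH2Cl2, 0 °C → rt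
Reagents that add atoms: chlorotrimethylsilane, C[Si](C)(C)Cl
Why: Bis-silylation prepares the hydroxy acid for silyl-triflate-catalysed acetalisation.

Step 10
Reactants: 16 trimethylsilyl (R)-2-[(trimethylsilyl)oxy]propanoate, 14 (R)-2-{[tert-butyl(diphenyl)silyl]oxymethyl}but-3-enal
Product: 17 (2R,5R)-2-[(2R)-1-{[tert-butyl(diphenyl)silyl]oxy}but-3-en-2-yl]-5-methyl-1,3-dioxolan-4-one
Conditions: TMSOTf (5 mol %), CH2Cl2, −78 °C
Reagents that add atoms: none
Why: Silyl-triflate-catalysed acetalisation of a bis-silylated α-hydroxy acid with an aldehyde under kinetic control should give the cis-2,5-disubstituted dioxolanone, so the acetal carbon (target C5) is set from the lactate centre and the aldehyde α-centre is not enolised at −78 °C.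

Step 11
Reactants: 17 (2R,5R)-2-[(2R)-1-{[tert-butyl(diphenyl)silyl]oxy}but-3-en-2-yl]-5-methyl-1,3-dioxolan-4-one
Product: 19 (2R,5S)-2-[(2R)-1-{[tert-butyl(diphenyl)silyl]oxy}but-3-en-2-yl]-5-methyl-5-(3-methylbut-2-en-1-yl)-1,3-dioxolan-4-one, via lithium enolate 18 (not isolated)
Conditions: LiN(i-Pr)2, THF, −78 °C; then prenyl bromide, −78 → −40 °C
Reagents that add atoms: 1-bromo-3-methylbut-2-ene, CC(C)=CCBr
Why: Enolate alkylation with self-regeneration of the stereocentre: the planar enolate is prenylated on the face opposite the C2 substituent, which sets the quaternary centre (target C10) with methyl cis and the new chain trans to that substituent.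

Step 12
Reactants: 19 (2R,5S)-2-[(2R)-1-{[tert-butyl(diphenyl)silyl]oxy}but-3-en-2-yl]-5-methyl-5-(3-methylbut-2-en-1-yl)-1,3-dioxolan-4-one
Product: 21 2-[(2R,5S)-2-[(2R)-1-{[tert-butyl(diphenyl)silyl]oxy}but-3-en-2-yl]-5-methyl-4-oxo-1,3-dioxolan-5-yl]acetaldehyde, via ozonide 20 (not isolated)
Conditions: O3, CH2Cl2, Sudan Red 7B (indicator), −78 °C; then PPh3, −78 °C → rt
Reagents that add atoms: ozone, [O-][O+]=O
Why: Chemoselective ozonolysis: the electron-rich trisubstituted prenyl alkene reacts much faster than the monosubstituted vinyl group, the dye marks the end point, and reduction of the ozonide gives the aldehyde.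

Step 13
Reactants: 21 2-[(2R,5S)-2-[(2R)-1-{[tert-butyl(diphenyl)silyl]oxy}but-3-en-2-yl]-5-methyl-4-oxo-1,3-dioxolan-5-yl]acetaldehyde, 5 trimethyl({3-[(trimethylsilyl)methyl]furan-2-yl}oxy)silane
Product: 24 hydroxy acid (oxepane ring A trans-fused to the α-methylene-γ-butyrolactone; (4R,5R,6S,7R,8R,10S)), via butenolide silyl ester 22 (not isolated), via bis-silylated oxepane lactone 23 (not isolated)
Conditions: TMSOTf (1.1 equiv), CH2Cl2, −78 °C; then TMSNTf2 (0.3 equiv), −78 → −30 °C; then aq. citric acid, THF
Reagents that add atoms: none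
Why: Proposed new method: TMSOTf silylates the lactone carbonyl of 21 and ionises the acyloxy C–O bond of the acetal, and the contact ion pair of the oxocarbenium ion (target C5=O+–C10) and the silyl carboxylate is attacked by C5 of furan 5 (target C6) anti to the departing carboxylate, giving butenolide 22 while the aldehyde, which silyl triflates activate far less than acetals at −78 °C, waits; 22 is an allylsilane of the 2-(silylmethyl)alkenoate kind, and once the stronger silyl Lewis acid TMSNTf2 activates the aldehyde its γ-carbon (target C7) adds to C8 in an intramolecular Hosomi–Sakurai reaction that moves the double bond to C11=C13 and leaves 23. The closest known reaction types are the Lewis-acid opening of dioxolanone and dioxanone acetals by silyl nucleophiles with inversion, the vinylogous Mukaiyama addition of 2-silyloxyfurans to oxocarbenium ions and the cyclisation of 2-(silylmethyl)alkenoates onto aldehydes; what is new is one furan serving as a 1,2-dinucleophile for both bonds in one flask. The oxepane ring A closes in the 7-exo-trig mode at the aldehyde carbon, and the lactone ring is brought in intact by the furan. C5 is set by inversion at the acetal carbon, C6 by an open antiperiplanar approach that keeps the furan oxygen away from the bulky tertiary alkoxy group (5,6-erythro), C7 by attack of the allylsilane on the face anti to its C6 substituent (trans lactone), and C8 by a chair-like seven-membered transition state with the silylated carbonyl oxygen pseudo-equatorial, cis to the C10 methyl and trans to the pseudo-axial silyl ester. The step needs the acetal to react before the aldehyde and the furan C5 before the allylsilane, which the acyloxy leaving group and the much higher nucleophilicity of the silyloxyfuran secure, and it needs the second bond at C7 and not at C13, which the SE2′ course of the allylsilane secures.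

Step 14
Reactants: 24 hydroxy acid
Product: 25 C8 angelate of 24 (free acid at C10)
Conditions: angelic acid, 2,4,6-trichlorobenzoyl chloride, Et3N, toluene, rt; then 24, 75 °C; aq. NaHCO3 work-up
Reagents that add atoms: angelic acid, C/C=C(/C)C(=O)O
Why: Yamaguchi esterification with the preformed mixed anhydride, run without DMAP to keep the Z geometry, should acylate the C8 alcohol with retention, and the hindered tertiary carboxylic acid is recovered as the free acid after the bicarbonate work-up.

Step 15
Reactants: 25 C8 angelate of 24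
Product: 27 vinyl ketone (C10 carries C(=O)CH=CH2), via acid chloride 26 (not isolated)
Conditions: 1-chloro-N,N,2-trimethylprop-1-en-1-amine, CH2Cl2, 0 °C → rt; then Bu3SnCH=CH2, PdCl(CH2Ph)(PPh3)2 (3 mol %), THF, 45 °C
Reagents that add atoms: tributyl(vinyl)stannane, C=C[Sn](CCCC)(CCCC)CCCC
Why: Neutral conversion of the acid into its chloride and Migita–Kosugi–Stille ketone synthesis should give the vinyl ketone, since palladium-catalysed acylation tolerates the lactone, the ester and the alkenes.

Step 16
Reactants: 27 vinyl ketone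
Product: 28 15-O-tert-butyldiphenylsilyl ether of the target
Conditions: second-generation Hoveyda–Grubbs catalyst (10 mol %), 1,4-benzoquinone (20 mol %), toluene (1 mM), 80 °C
Reagents that add atoms: none
Why: Ring-closing metathesis between the vinyl ketone and the C4 vinyl group closes the seven-membered Z-enone ring B across the trans-related C5 and C10 substituents of ring A, as in metathesis closures of inside–outside bicyclo[4.4.1]undecane carbocycles; the 1,1-disubstituted methylene lactone and the trisubstituted angelate are poor partners, and closure onto C11 would need a bridgehead alkene.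

Step 17
Reactants: 28 15-O-tert-butyldiphenylsilyl ether of the target
Product: 29 CNP0274187.1 (target)
Conditions: HF·pyridine, pyridine, THF, 0 °C → rt
Reagents that add atoms: none
Why: Fluoride cleavage of the silyl ether under buffered, non-basic conditions should spare the angelate, the methylene lactone and the base-sensitive δ-alkoxy enone.

**Compound list**
1 | furan-2(5H)-one | O=C1OCC=C1 | starting material
2 | trans-3,4-dibromodihydrofuran-2(3H)-one (racemic, one enantiomer drawn) | O=C1OC[C@@H](Br)[C@@H]1Br | intermediate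
3 | 3-bromofuran-2(5H)-one | O=C1OCC=C1Br | intermediate
4 | 3-[(trimethylsilyl)methyl]furan-2(5H)-one | C[Si](C)(C)CC1=CCOC1=O | intermediate
5 | trimethyl({3-[(trimethylsilyl)methyl]furan-2-yl}oxy)silane | C[Si](C)(C)Cc1ccoc1O[Si](C)(C)C | intermediate
6 | (S)-4-benzyloxazolidin-2-one | O=C1N[C@@H](Cc2ccccc2)CO1 | starting material
7 | but-3-enoic acid | C=CCC(=O)O | starting material
8 | but-3-enoic pivalic anhydride | C=CCC(=O)OC(=O)C(C)(C)C | intermediate
9 | (S)-4-benzyl-3-(but-3-enoyl)oxazolidin-2-one | C=CCC(=O)N1[C@@H](Cc2ccccc2)COC1=O | intermediate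
10 | trichlorotitanium (Z)-dienolate of 9 | C=C/C=C(\O[Ti](Cl)(Cl)Cl)N1[C@@H](Cc2ccccc2)COC1=O | intermediate
11 | (S)-4-benzyl-3-[(R)-2-(hydroxymethyl)but-3-enoyl]oxazolidin-2-one | C=C[C@H](CO)C(=O)N1[C@@H](Cc2ccccc2)COC1=O | intermediate
12 | (S)-4-benzyl-3-[(R)-2-{[tert-butyl(diphenyl)silyl]oxymethyl}but-3-enoyl]oxazolidin-2-one | C=C[C@H](CO[Si](c1ccccc1)(c1ccccc1)C(C)(C)C)C(=O)N1[C@@H](Cc2ccccc2)COC1=O | intermediate
13 | (S)-2-{[tert-butyl(diphenyl)silyl]oxymethyl}but-3-en-1-ol | C=C[C@H](CO[Si](c1ccccc1)(c1ccccc1)C(C)(C)C)CO | intermediate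
14 | (R)-2-{[tert-butyl(diphenyl)silyl]oxymethyl}but-3-enal | C=C[C@H](CO[Si](c1ccccc1)(c1ccccc1)C(C)(C)C)C=O | intermediate
15 | (R)-lactic acid | C[C@@H](O)C(=O)O | starting material
16 | trimethylsilyl (R)-2-[(trimethylsilyl)oxy]propanoate | C[C@@H](O[Si](C)(C)C)C(=O)O[Si](C)(C)C | intermediate
17 | (2R,5R)-2-[(2R)-1-{[tert-butyl(diphenyl)silyl]oxy}but-3-en-2-yl]-5-methyl-1,3-dioxolan-4-one (cis) | C[C@H]1O[C@@H]([C@H](C=C)CO[Si](c2ccccc2)(c2ccccc2)C(C)(C)C)OC1=O | intermediate
18 | lithium enolate of 17 | CC1=C(O[Li])O[C@H]([C@H](C=C)CO[Si](c2ccccc2)(c2ccccc2)C(C)(C)C)O1 | intermediate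
19 | (2R,5S)-2-[(2R)-1-{[tert-butyl(diphenyl)silyl]oxy}but-3-en-2-yl]-5-methyl-5-(3-methylbut-2-en-1-yl)-1,3-dioxolan-4-one | CC(C)=CC[C@]1(C)O[C@@H]([C@H](C=C)CO[Si](c2ccccc2)(c2ccccc2)C(C)(C)C)OC1=O | intermediate
20 | secondary ozonide of 19 (3,3-dimethyl-1,2,4-trioxolan-5-yl in place of the alkene; epimers at the trioxolane CH) | CC1(C)OOC(C[C@]2(C)O[C@@H]([C@H](C=C)CO[Si](c3ccccc3)(c3ccccc3)C(C)(C)C)OC2=O)O1 | intermediate
21 | 2-[(2R,5S)-2-[(2R)-1-{[tert-butyl(diphenyl)silyl]oxy}but-3-en-2-yl]-5-methyl-4-oxo-1,3-dioxolan-5-yl]acetaldehyde | O=CC[C@]1(C)O[C@@H]([C@H](C=C)CO[Si](c2ccccc2)(c2ccccc2)C(C)(C)C)OC1=O | intermediate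
22 | ring-opened adduct as trimethylsilyl ester: 3-[(trimethylsilyl)methyl]furan-2(5H)-one joined at its C5 (target C6) to C5; ether oxygen to C10, which bears CH3, CH2CHO and CO2SiMe3; (4R,5R,6S,10S) | C[Si](C)(C)CC1=C[C@H](OC1=O)[C@H](O[C@@](C)(CC=O)C(=O)O[Si](C)(C)C)[C@H](C=C)CO[Si](c2ccccc2)(c2ccccc2)C(C)(C)C | intermediate
23 | trimethylsilyl ester and C8 trimethylsilyl ether of 24 | C=C1C(=O)O[C@@H]2[C@H](O[C@@](C)(C[C@@H](O[Si](C)(C)C)[C@@H]12)C(=O)O[Si](C)(C)C)[C@H](C=C)CO[Si](c3ccccc3)(c3ccccc3)C(C)(C)C | intermediate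
24 | hydroxy acid: oxepane ring A (O, C5–C10) trans-fused at C6–C7 to the α-methylene-γ-butyrolactone; OH at C8; CH3 and CO2H at C10; (2R)-1-silyloxybut-3-en-2-yl at C5; (4R,5R,6S,7R,8R,10S) | C=C1C(=O)O[C@@H]2[C@H](O[C@@](C)(C[C@@H](O)[C@@H]12)C(=O)O)[C@H](C=C)CO[Si](c3ccccc3)(c3ccccc3)C(C)(C)C | intermediate
25 | C8 angelate of 24 | C=C1C(=O)O[C@@H]2[C@H](O[C@@](C)(C[C@@H](OC(=O)/C(C)=C\C)[C@@H]12)C(=O)O)[C@H](C=C)CO[Si](c3ccccc3)(c3ccccc3)C(C)(C)C | intermediate
26 | acid chloride of 25 | C=C1C(=O)O[C@@H]2[C@H](O[C@@](C)(C[C@@H](OC(=O)/C(C)=C\C)[C@@H]12)C(=O)Cl)[C@H](C=C)CO[Si](c3ccccc3)(c3ccccc3)C(C)(C)C | intermediate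
27 | vinyl ketone: 25 with C(=O)CH=CH2 at C10 in place of CO2H | C=C1C(=O)O[C@@H]2[C@H](O[C@@](C)(C[C@@H](OC(=O)/C(C)=C\C)[C@@H]12)C(=O)C=C)[C@H](C=C)CO[Si](c3ccccc3)(c3ccccc3)C(C)(C)C | intermediate
28 | 15-O-tert-butyldiphenylsilyl ether of the target | C=C1C(=O)O[C@@H]2[C@@H]3O[C@@](C)(C[C@@H](OC(=O)/C(C)=C\C)[C@@H]12)C(=O)C=C[C@@H]3CO[Si](c4ccccc4)(c4ccccc4)C(C)(C)C | intermediate
29 | CNP0274187.1: (4R,5R,6S,7R,8R,10S)-8-angeloyloxy-15-hydroxy-1-oxo-5,10-epoxygermacra-2Z,11(13)-dien-12,6-olide | C=C1C(=O)O[C@@H]2[C@@H]3O[C@@](C)(C[C@@H](OC(=O)/C(C)=C\C)[C@@H]12)C(=O)C=C[C@@H]3CO | target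

**Totals**
Total step count: 17. Longest linear sequence: 13 steps (steps 4–8, then 10–17).

**Steps most likely to fail**

Step 13 (proposed new method). The first C–C bond may form with low simple diastereoselection (C6 against C5), and the electron-poor allylsilane may be protodesilylated before it reaches the aldehyde. The fallback sets out from 21 and 5 and returns at 24, and it uncouples the two bond formations. TMSOTf alone at −78 °C with an aqueous quench stops after the first bond at the butenolide acid F1, a known vinylogous Mukaiyama addition to an acyloxy acetal. The C6 epimers of F1 can be separated, or equilibrated with Et3N through the furan dienolate. The allylsilane is then closed onto the aldehyde in a separate Hosomi–Sakurai cyclisation with TiCl4 at −78 °C, as known for 2-(silylmethyl)alkenoates, to give 24.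

Step 16. Ring closure has to build the strain of the trans-bridged bicycle and may be outrun by oligomerising cross-metathesis or by alkene isomerisation. The fallback sets out from 27 and returns at 28. Luche reduction (NaBH4, CeCl3·7H2O, MeOH, −78 °C) of the vinyl ketone gives the allylic alcohols F2 (both C1 epimers), in which C1 is sp3 and the alkene is a better metathesis partner. Ring-closing metathesis then gives the bicyclic allylic alcohol F3, and oxidation with MnO2 restores the enone 28.

Step 14. Acyl transfer to the free carboxylic acid, Z to E isomerisation of the angelate, or migration of the lactone to the C8 oxygen may occur under the warm basic conditions. The fallback sets out from 24 and returns at 25. The acid is first masked as the allyl ester F4 (allyl bromide, KHCO3, DMF; carboxylate alkylation leaves the secondary alcohol alone). The alcohol is then esterified with the angelic mixed anhydride at lower temperature to give the allyl ester angelate F5. The allyl ester is removed with Pd(PPh3)4 and morpholine to give 25.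

**Further compounds**
F1 | step 13 | butenolide acid (free acid of 22) | C[Si](C)(C)CC1=C[C@H](OC1=O)[C@H](O[C@@](C)(CC=O)C(=O)O)[C@H](C=C)CO[Si](c2ccccc2)(c2ccccc2)C(C)(C)C
F2 | step 16 | allylic alcohols from 27 (C1 epimers) | C=C1C(=O)O[C@@H]2[C@H](O[C@@](C)(C[C@@H](OC(=O)/C(C)=C\C)[C@@H]12)C(O)C=C)[C@H](C=C)CO[Si](c3ccccc3)(c3ccccc3)C(C)(C)C
F3 | step 16 | bicyclic allylic alcohol (C1 epimers) | C=C1C(=O)O[C@@H]2[C@@H]3O[C@@](C)(C[C@@H](OC(=O)/C(C)=C\C)[C@@H]12)C(O)C=C[C@@H]3CO[Si](c4ccccc4)(c4ccccc4)C(C)(C)C
F4 | step 14 | allyl ester of 24 | C=C1C(=O)O[C@@H]2[C@H](O[C@@](C)(C[C@@H](O)[C@@H]12)C(=O)OCC=C)[C@H](C=C)CO[Si](c3ccccc3)(c3ccccc3)C(C)(C)C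
F5 | step 14 | allyl ester angelate | C=C1C(=O)O[C@@H]2[C@H](O[C@@](C)(C[C@@H](OC(=O)/C(C)=C\C)[C@@H]12)C(=O)OCC=C)[C@H](C=C)CO[Si](c3ccccc3)(c3ccccc3)C(C)(C)C
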